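All runs were generated by integration for substances that don't exist; scatter was added.

**Time counted.** Time at temperature is what I counted here: how many lifetimes a Z spent beside L before the reading.

| setting | north-east | east | midnight | winter | dawn | spring |
|---|---|---|---|---|---|---|
| D | 0.13 M | 0.13 M | 0.13 M | 0.13 M | 0.13 M | 0.13 M |
| L | 6.5 mM | 9.8 mM | 13 mM | 13 mM | 13 mM | 13 mM |
| temperature | 28 °C | 55 °C | 65 °C |  | 15 °C | 40 °C |
| remark | run made earlier | run made earlier |  | at 15 °C until 4.0 min, from then on at 65 °C |  |  |
| time |  |  | 8.0 min | 8.0 min | 8.0 min | 8.0 min |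

| run | time / min | Z / % | X / % | D / % |
|---|---|---|---|---|
| north-east | 2.00 | 2.4 | 0.4 | 98.5 |
| north-east | 6.00 | 6.5 | 0.2 | 95.1 |
| north-east | 10.0 | 9.9 | 1.9 | 91.5 |
| north-east | 15.0 | 12.2 | 0.9 | 86.5 |
| north-east | 25.0 | 19.3 | 2.7 | 78.8 |
| north-east | 30.0 | 21.7 | 4.2 | 75.2 |
| east | 1.33 | 23.0 | 2.0 | 74.9 |
| east | 2.50 | 33.7 | 9.8 | 58.6 |
| east | 4.00 | 38.6 | 12.6 | 47.4 |
| east | 5.00 | 39.4 | 19.5 | 41.5 |
| east | 6.00 | 37.9 | 22.2 | 36.8 |
| east | 8.00 | 38.1 | 33.5 | 32.6 |

(each reading ± 1 percentage point)

1. which flask leads in share of Z in all that became Z or X ("all alike" within 1.5 percentage points) (midnight / winter / dawn / spring / all alike)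
2. share of Z in all that became Z or X, midnight
3. share of Z in all that became Z or X, winter
4. share of Z in all that became Z or X, dawn
5. share of Z in all that became Z or X, spring

- on the list of suspects stand: D <-> Z; Z + L <-> X + L; Z -> E
- the share counts what is present at the end, not what went on to other products

**Two clocks.** The first east reading of [D] gave a loss constant of 0.217 min⁻¹, and the last north-east reading gave 0.009501 min⁻¹, a factor of 22.9 across that temperature step. In the east run X climbed between 4.00 min and 8.00 min while [Z] stood near 39.4 %, so Z went net to X at 0.133 min⁻¹. The north-east run, using final X and mid-run Z, gave 0.0115 min⁻¹. I treated this step as pseudo-first-order in [Z], proportional to [L]. Per unit of [L], the factor was 7.66. These are readings, with their scatter, and I assumed a constant factor per degree.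

**Midnight curve.** Carried to midnight, D's constant became 0.693 min⁻¹, which was also the starting slope of [Z] as a fraction of the charge. D's lifetime in the midnight flask was 1.44 min. Z's lifetime against L in the midnight flask became 2.67 min. Taken one way, the steps put the knee of [Z] in the midnight flask at 1.93 min.

Z arrives about one D lifetime late, so I divided the time after that delay by Z's lifetime. This lifetime count came to 2.45 at the midnight reading, and I took the share as exp(−count). On this reckoning [Z] and [X] cross at a count of 0.693, which in the midnight flask is 3.30 min. At the midnight reading my share was 8.61 %, still falling. At dawn's temperature the lifetime was 116 min, far longer than 8.0 min, so dawn was my pick.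

**The forecast.** It named dawn, with 19 % for midnight, 42 % for winter, 97 % for dawn and 81 % for spring. Its midnight figure stood above mine. On X it said: “No reverse X→Z is visible, and the mass balance shows little E.”

**The flasks.** Dawn came first at 96.6 %, then spring at 77.3 %, winter at 45.4 % and midnight at 32.3 %, which was 13 percentage points above the forecast.

    D ⇌ Z (K = 2.10, k = 0.0440 min⁻¹, Ea = 97.0 kJ mol⁻¹, ΔH = −7.00 kJ mol⁻¹)
    Z + L ⇌ X + L, rate k2*[L]*[Z] forward; the back reaction follows from the equilibrium constant (K = 1.90, k = 5.30 L mol⁻¹ min⁻¹, Ea = 62.0 kJ mol⁻¹, ΔH = 10.0 kJ mol⁻¹)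
    Z → E (k = 2.40 × 10⁻⁵ min⁻¹, Ea = 115 kJ mol⁻¹)
    (constants at 40 °C)

**Count applied.** At midnight the count of 2.45 gave 8.61 %, but the flask gave 32.3 %, which was 24 points above it. At 80.0 min the midnight share stood at 28.4 %. I ran the same count on the neighbour, which was midnight with 0.0052 M of L. Z's lifetime stretched to 6.68 min, the count fell to 0.981, and exp(−count) gave 37.5 %. That flask gave 46.8 %, a smaller gap than midnight's, at 9.3 points.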